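**Retrosynthetic overview**

1. Target 32 [(1R,5R,6S) core, tertiary OH syn to the oxirane oxygen] ⇐ Stille coupling of vinylstannane 23 with bromodienamide 31 (lower trienamide chain last).
2. 23 ⇐ hydroxyl-directed nucleophilic epoxidation of p-quinol 22 ⇐ fluoride unmasking of cyclohexa-2,5-dienone 21.
3. 21 ⇐ nickel-catalysed [4+2] insertion of terminal ynamide 9 (already carrying the upper dienoyl chain) into the C1–C4 σ bond of enantioenriched cyclobutenone 20; this forms C2–C3 and C4–C5 of the core.
4. Enabling feature: in the carbocycle of the 7-oxabicyclo[4.1.0]heptenone, C5(OH)(trienyl)–C6–C1–C2(=O) (carbinol, the two oxirane carbons, ketone) is a contiguous four-carbon chain flanked by the two-carbon enamide C3(N)=C4H. It maps onto a 4-oxycyclobut-2-enone whose strained acyl–allyl bond can be cut and re-sewn around an alkyne, carrying the C5 stereocentre across unchanged.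
5. 20 ⇐ squaric acid 10 (menthyl auxiliary, stannylvinyllithium addition, carbonyl transposition). Ring order: cyclobutenone (sacrificial) → six-membered carbocycle (step 10) → oxirane (step 12).

Key step: step 10

Assumption: the sense of 1,3-induction by the menthyl group in step 7 cannot be predicted with confidence; the route is written for whichever menthol enantiomer proves to favour the (4R) epimer, with that epimer isolated by chromatography.

**Route**

Step 1
Reactants: 1 cyclohexanecarbaldehyde; 2 triethyl (E)-4-phosphonocrotonate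
Product: 3 ethyl (2E,4E)-5-cyclohexylpenta-2,4-dienoate
Conditions: LiN(SiMe3)2, THF, −78 °C → 0 °C
Reagents that add atoms: none
Why: Vinylogous Horner–Wadsworth–Emmons olefination, in which the stabilised phosphonate anion should give the (2E,4E)-dienoate.

Step 2
Reactants: 3 ethyl (2E,4E)-5-cyclohexylpenta-2,4-dienoate
Product: 4 (2E,4E)-5-cyclohexylpenta-2,4-dienoic acid
Conditions: LiOH·H2O, THF/MeOH/H2O, rt; then 1 M HCl
Reagents that add atoms: lithium hydroxide [Li+].[OH-]
Why: Ester saponification, to which the conjugated diene is inert at room temperature.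

Step 3
Reactants: 4 (2E,4E)-5-cyclohexylpenta-2,4-dienoic acid
Product: 7 2-(trimethylsilyl)ethyl N-[(2E,4E)-5-cyclohexylpenta-2,4-dienoyl]carbamate, via dienoyl chloride 5 (not isolated), via dienoyl isocyanate 6 (not isolated)
Conditions: (COCl)2, DMF (cat.), CH2Cl2, 0 °C → rt, evaporate; AgOCN, toluene, 60 °C; then Me3SiCH2CH2OH, 0 °C → rt
Reagents that add atoms: silver cyanate [Ag+].[O-]C#N; 2-(trimethylsilyl)ethanol C[Si](C)(C)CCO
Why: Acid chloride formation, metathesis with silver cyanate to the acyl isocyanate and addition of the alcohol across N=C=O should give the N-acyl carbamate, which puts a fluoride-labile second substituent (Teoc) on nitrogen.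

Step 4
Reactants: 7 2-(trimethylsilyl)ethyl N-[(2E,4E)-5-cyclohexylpenta-2,4-dienoyl]carbamate
Product: 9 2-(trimethylsilyl)ethyl N-[(2E,4E)-5-cyclohexylpenta-2,4-dienoyl]-N-ethynylcarbamate, via silylated ynamide 8 (not isolated)
Conditions: KN(SiMe3)2, toluene, 0 °C; PhI(C≡CSiMe3)OTf, 0 °C → rt; then TBAF (1.05 equiv), AcOH, THF, −40 °C
Reagents that add atoms: phenyl[(trimethylsilyl)ethynyl]iodonium triflate C[Si](C)(C)C#C[I+]c1ccccc1.[O-]S(=O)(=O)C(F)(F)F
Why: N-Alkynylation of a soft imide-type anion with an alkynyl iodonium salt (conjugate addition, loss of iodobenzene, 1,2-silyl shift of the alkylidene carbene), followed by fluoride cleavage of the alkynyl C–Si bond, which should be far faster at −40 °C than attack on the Teoc group.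

Step 5
Reactants: 10 squaric acid; 11 menthol, used in 2.2 equiv [enantiomer giving mainly the (4R) epimer in step 7]
Product: 12 dimenthyl squarate
Conditions: 11 (2.2 equiv), toluene, reflux, Dean–Stark
Reagents that add atoms: menthol (second equivalent of 11) CC(C)C1CCC(C)CC1O
Why: Twofold azeotropic esterification of the vinylogous diacid, in which each acidic hydroxyl is replaced by a menthyloxy group by addition–elimination at the ring carbon with loss of water, so that two equivalents of 11 are consumed and the C–O bonds and stereocentres of the auxiliary stay untouched.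

Step 6
Reactants: 12 dimenthyl squarate
Product: 14 3-(menthyloxy)cyclobut-3-ene-1,2-dione, via hydroxycyclobutenone 13 (not isolated)
Conditions: LiAlH(OtBu)3, THF, −78 → −20 °C; then 6 M HCl, CH2Cl2, 0 °C
Reagents that add atoms: water O (oxygen of the new C2 carbonyl; the original hydroxyl leaves as water)
Why: 1,2-Reduction of one vinylogous ester carbonyl and acid-promoted allylic transposition with loss of one menthol is the standard squarate-to-semisquarate conversion.

Step 7
Reactants: 14 3-(menthyloxy)cyclobut-3-ene-1,2-dione; 15 (E)-1,2-bis(tributylstannyl)ethene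
Product: 17 (4R)-4-hydroxy-3-(menthyloxy)-4-[(E)-2-(tributylstannyl)ethenyl]cyclobut-2-en-1-one, via vinyllithium 16 (not isolated)
Conditions: 15, n-BuLi, THF, −78 °C; then 14, −78 °C; sat. aq. NH4Cl; chromatographic separation of the C4 epimers
Reagents that add atoms: none
Why: Tin–lithium exchange gives the (E)-vinyllithium with retention, which should add 1,2 to the ketone-like carbonyl (the one not in vinylogous-ester conjugation); the new carbinol centre forms under 1,3-induction from the adjacent menthyloxy group, expected to be modest, and the (4R) epimer is secured by separating the two diastereomers.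

Step 8
Reactants: 17 (4R)-4-hydroxy-3-(menthyloxy)-4-[(E)-2-(tributylstannyl)ethenyl]cyclobut-2-en-1-one
Product: 18 (4R)-3-(menthyloxy)-4-(triethylsilyloxy)-4-[(E)-2-(tributylstannyl)ethenyl]cyclobut-2-en-1-one
Conditions: TESOTf, 2,6-lutidine, CH2Cl2, −78 → 0 °C
Reagents that add atoms: triethylsilyl triflate CC[Si](CC)(CC)OS(=O)(=O)C(F)(F)F
Why: Silyl triflate silylation of the hindered tertiary alcohol, giving a fluoride-labile ether that prevents lactonisation once the four-membered ring is opened.

Step 9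
Reactants: 18 (4R)-3-(menthyloxy)-4-(triethylsilyloxy)-4-[(E)-2-(tributylstannyl)ethenyl]cyclobut-2-en-1-one
Product: 20 (4R)-4-(triethylsilyloxy)-4-[(E)-2-(tributylstannyl)ethenyl]cyclobut-2-en-1-one, via cyclobutenol 19 (not isolated)
Conditions: i-Bu2AlH, toluene, −78 °C; then 0.5 M aq. oxalic acid, Et2O, 0 °C; product kept cold and used at once
Reagents that add atoms: water O (oxygen of the new carbonyl; the reduced carbinol oxygen leaves as water)
Why: Stork–Danheiser-type carbonyl transposition (1,2-reduction of the vinylogous ester, mild acid hydrolysis of the 3-alkoxycyclobutenol, dehydration) should place the ketone next to the carbinol carbon, leave C2 and C3 unsubstituted and release the auxiliary without touching the stereocentre.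

Step 10
Reactants: 20 (4R)-4-(triethylsilyloxy)-4-[(E)-2-(tributylstannyl)ethenyl]cyclobut-2-en-1-one; 9 2-(trimethylsilyl)ethyl N-[(2E,4E)-5-cyclohexylpenta-2,4-dienoyl]-N-ethynylcarbamate
Product: 21 2-(trimethylsilyl)ethyl N-[(2E,4E)-5-cyclohexylpenta-2,4-dienoyl]-N-{(3S)-6-oxo-3-(triethylsilyloxy)-3-[(E)-2-(tributylstannyl)ethenyl]cyclohexa-1,4-dien-1-yl}carbamate
Conditions: Ni(cod)2 (10 mol%), PPh3 (20 mol%), toluene, 0 °C, slow addition of 9 (1.5 equiv), then rt
Reagents that add atoms: none
Why: Proposed new method: zerovalent nickel should insert into the strained acyl–allyl σ bond C1–C4 of 20 with retention at C4 to give a five-membered acyl(allyl)nickel metallacycle; syn 1,2-insertion of the terminal alkyne of 9 into the Ni–C4 bond then puts the quaternary carbon on the unsubstituted alkyne terminus and nickel on the nitrogen-bearing carbon, and C(acyl)–C(sp2) reductive elimination from the seven-membered nickelacycle forms the second bond and releases the catalyst. The closest known reaction type is the nickel-catalysed [4+2] benzannulation of cyclobutenones with alkynes (with the related nickel- and rhodium-catalysed cut-and-sew insertions into cyclobutanones); new here are the 4,4-disubstituted cyclobutenone, which cannot aromatise and so should stop at the cyclohexa-2,5-dienone, and the ynamide partner. The six-membered ring is closed by formal [4+2] insertion of the two alkyne carbons into the cleaved C1–C4 bond, the closing event being the reductive elimination. No new stereocentre is created: the carbinol centre is carried through because oxidative addition, migratory insertion and the ring-constrained allylnickel bonding all keep nickel on one face of C4, provided the metallacycle does not dissociate to the free, achiral vinylketene, which the low temperature is meant to prevent. The step needs regioselectivity (C4 to the CH terminus, acyl to the N-bearing carbon), which the steric demand of the quaternary C4 and chelation of an imide carbonyl to nickel (as in chelation-controlled carbometalation of ynamides) should secure, and chemoselectivity over thermal ring opening with 6π-electrocyclisation onto the C4 vinyl group and over alkyne oligomerisation, which 0 °C and slow addition of 9 should secure.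

Step 11
Reactants: 21 2-(trimethylsilyl)ethyl N-[(2E,4E)-5-cyclohexylpenta-2,4-dienoyl]-N-{(3S)-6-oxo-3-(triethylsilyloxy)-3-[(E)-2-(tributylstannyl)ethenyl]cyclohexa-1,4-dien-1-yl}carbamate
Product: 22 (2E,4E)-5-cyclohexyl-N-{(3S)-3-hydroxy-6-oxo-3-[(E)-2-(tributylstannyl)ethenyl]cyclohexa-1,4-dien-1-yl}penta-2,4-dienamide
Conditions: TBAF (2.5 equiv), AcOH (2.5 equiv), THF, 0 °C → rt
Reagents that add atoms: none
Why: Fluoride should cleave the triethylsilyl ether and trigger β-elimination of the Teoc group (ethene, CO2), unmasking the tertiary alcohol and the secondary enamide in one operation, with acetic acid as buffer and the vinylstannane inert to fluoride.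

Step 12
Reactants: 22 (2E,4E)-5-cyclohexyl-N-{(3S)-3-hydroxy-6-oxo-3-[(E)-2-(tributylstannyl)ethenyl]cyclohexa-1,4-dien-1-yl}penta-2,4-dienamide
Product: 23 (2E,4E)-5-cyclohexyl-N-{(1R,5S,6S)-5-hydroxy-2-oxo-5-[(E)-2-(tributylstannyl)ethenyl]-7-oxabicyclo[4.1.0]hept-3-en-3-yl}penta-2,4-dienamide
Conditions: t-BuOOH (decane), DBU, CH2Cl2, 0 °C
Reagents that add atoms: tert-butyl hydroperoxide CC(C)(C)OO
Why: Weitz–Scheffer nucleophilic epoxidation, in which the hydroperoxide anion should attack the unsubstituted enone arm (the amido-bearing arm is deactivated at its β-carbon by the enamide nitrogen) and be delivered by hydrogen bonding to the tertiary hydroxyl and away from the bulky stannylvinyl group, so that both oxirane centres are set syn to the hydroxyl.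

Step 13
Reactants: 24 glutaconaldehyde potassium salt
Product: 25 (2E,4E)-5-bromopenta-2,4-dienal
Conditions: PPh3, Br2, CH2Cl2, 0 °C → rt
Reagents that add atoms: bromine BrBr (delivered as Ph3PBr2)
Why: The dienolate oxygen is activated as an oxyphosphonium ion and replaced by bromide in an addition–elimination, which should give the thermodynamically preferred (2E,4E)-bromodienal.

Step 14
Reactants: 25 (2E,4E)-5-bromopenta-2,4-dienal
Product: 26 (2E,4E)-5-bromopenta-2,4-dienoic acid
Conditions: NaClO2, NaH2PO4, 2-methylbut-2-ene, t-BuOH/H2O, 0 °C → rt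
Reagents that add atoms: sodium chlorite [Na+].[O-]Cl=O
Why: Pinnick oxidation of the aldehyde, with the alkene scavenger protecting the bromodiene from hypochlorous acid.

Step 15
Reactants: 27 cyclopentane-1,3-dione
Product: 28 2-(hydroxyimino)cyclopentane-1,3-dione
Conditions: NaNO2, aq. HCl, 0 °C
Reagents that add atoms: sodium nitrite [Na+].[O-]N=O
Why: Nitrosation of the activated methylene of the 1,3-dione should give the 2-oxime.

Step 16
Reactants: 28 2-(hydroxyimino)cyclopentane-1,3-dione
Product: 29 2-amino-3-hydroxycyclopent-2-en-1-one hydrochloride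
Conditions: H2 (1 atm), Pd/C, HCl, EtOH, rt
Reagents that add atoms: hydrogen chloride Cl
Why: Catalytic hydrogenation of the oxime in acid should give the amine, isolated as the stable hydrochloride of the enolised 2-amino-1,3-dione.

Step 17
Reactants: 26 (2E,4E)-5-bromopenta-2,4-dienoic acid; 29 2-amino-3-hydroxycyclopent-2-en-1-one hydrochloride
Product: 31 (2E,4E)-5-bromo-N-(2-hydroxy-5-oxocyclopent-1-en-1-yl)penta-2,4-dienamide, via bromodienoyl chloride 30 (not isolated)
Conditions: (COCl)2, DMF (cat.), CH2Cl2, 0 °C; then 29, N-methylmorpholine, THF, 0 °C → rt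
Reagents that add atoms: none
Why: Acid chloride formation and N-acylation of the aminoenone (amide formation), in which any O-acylated enol ester should transfer its acyl group to nitrogen.

Step 18
Reactants: 23 (2E,4E)-5-cyclohexyl-N-{(1R,5S,6S)-5-hydroxy-2-oxo-5-[(E)-2-(tributylstannyl)ethenyl]-7-oxabicyclo[4.1.0]hept-3-en-3-yl}penta-2,4-dienamide; 31 (2E,4E)-5-bromo-N-(2-hydroxy-5-oxocyclopent-1-en-1-yl)penta-2,4-dienamide
Product: 32 (2E,4E)-5-cyclohexyl-N-[(1R,5R,6S)-5-hydroxy-5-{(1E,3E,5E)-7-[(2-hydroxy-5-oxocyclopent-1-en-1-yl)amino]-7-oxohepta-1,3,5-trien-1-yl}-2-oxo-7-oxabicyclo[4.1.0]hept-3-en-3-yl]penta-2,4-dienamide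
Conditions: PdCl2(MeCN)2 (10 mol%), DMF, rt, dark
Reagents that add atoms: none
Why: Ligand-free Stille coupling should join the vinylstannane and the bromodiene with retention of both alkene geometries under neutral conditions that tolerate the free hydroxyl, the epoxy ketone and the acidic enaminone, and it affects no stereocentre.

**Compound list**

1 | cyclohexanecarbaldehyde | O=CC1CCCCC1 | starting material
2 | triethyl (E)-4-phosphonocrotonate | CCOC(=O)/C=C/CP(=O)(OCC)OCC | starting material
3 | ethyl (2E,4E)-5-cyclohexylpenta-2,4-dienoate | CCOC(=O)/C=C/C=C/C1CCCCC1 | intermediate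
4 | (2E,4E)-5-cyclohexylpenta-2,4-dienoic acid | OC(=O)/C=C/C=C/C1CCCCC1 | intermediate
5 | (2E,4E)-5-cyclohexylpenta-2,4-dienoyl chloride | ClC(=O)/C=C/C=C/C1CCCCC1 | intermediate
6 | (2E,4E)-5-cyclohexylpenta-2,4-dienoyl isocyanate | O=C=NC(=O)/C=C/C=C/C1CCCCC1 | intermediate
7 | 2-(trimethylsilyl)ethyl N-[(2E,4E)-5-cyclohexylpenta-2,4-dienoyl]carbamate | C[Si](C)(C)CCOC(=O)NC(=O)/C=C/C=C/C1CCCCC1 | intermediate
8 | 2-(trimethylsilyl)ethyl N-[(2E,4E)-5-cyclohexylpenta-2,4-dienoyl]-N-[(trimethylsilyl)ethynyl]carbamate | C[Si](C)(C)C#CN(C(=O)OCC[Si](C)(C)C)C(=O)/C=C/C=C/C1CCCCC1 | intermediate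
9 | 2-(trimethylsilyl)ethyl N-[(2E,4E)-5-cyclohexylpenta-2,4-dienoyl]-N-ethynylcarbamate | C#CN(C(=O)OCC[Si](C)(C)C)C(=O)/C=C/C=C/C1CCCCC1 | intermediate
10 | squaric acid (3,4-dihydroxycyclobut-3-ene-1,2-dione) | O=C1C(O)=C(O)C1=O | starting material
11 | menthol, 5-methyl-2-(propan-2-yl)cyclohexan-1-ol (one enantiomer; menthyl configuration not encoded in the SMILES of 11–14 and 17–19) | CC(C)C1CCC(C)CC1O | starting material
12 | dimenthyl squarate | O=C1C(=O)C(OC2CC(C)CCC2C(C)C)=C1OC1CC(C)CCC1C(C)C | intermediate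
13 | 4-hydroxy-2,3-bis(menthyloxy)cyclobut-2-en-1-one (both C4 epimers) | O=C1C(OC2CC(C)CCC2C(C)C)=C(OC2CC(C)CCC2C(C)C)C1O | intermediate
14 | 3-(menthyloxy)cyclobut-3-ene-1,2-dione | O=C1C=C(OC2CC(C)CCC2C(C)C)C1=O | intermediate
15 | (E)-1,2-bis(tributylstannyl)ethene | CCCC[Sn](CCCC)(CCCC)/C=C/[Sn](CCCC)(CCCC)CCCC | starting material
16 | (E)-2-(tributylstannyl)ethenyllithium | [Li]/C=C/[Sn](CCCC)(CCCC)CCCC | intermediate
17 | (4R)-4-hydroxy-3-(menthyloxy)-4-[(E)-2-(tributylstannyl)ethenyl]cyclobut-2-en-1-one | O=C1C=C(OC2CC(C)CCC2C(C)C)[C@]1(O)/C=C/[Sn](CCCC)(CCCC)CCCC | intermediate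
18 | (4R)-3-(menthyloxy)-4-(triethylsilyloxy)-4-[(E)-2-(tributylstannyl)ethenyl]cyclobut-2-en-1-one | O=C1C=C(OC2CC(C)CCC2C(C)C)[C@]1(O[Si](CC)(CC)CC)/C=C/[Sn](CCCC)(CCCC)CCCC | intermediate
19 | (4S)-3-(menthyloxy)-4-(triethylsilyloxy)-4-[(E)-2-(tributylstannyl)ethenyl]cyclobut-2-en-1-ol (both C1 epimers) | OC1C=C(OC2CC(C)CCC2C(C)C)[C@]1(O[Si](CC)(CC)CC)/C=C/[Sn](CCCC)(CCCC)CCCC | intermediate
20 | (4R)-4-(triethylsilyloxy)-4-[(E)-2-(tributylstannyl)ethenyl]cyclobut-2-en-1-one | O=C1[C@](O[Si](CC)(CC)CC)(/C=C/[Sn](CCCC)(CCCC)CCCC)C=C1 | intermediate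
21 | 2-(trimethylsilyl)ethyl N-[(2E,4E)-5-cyclohexylpenta-2,4-dienoyl]-N-{(3S)-6-oxo-3-(triethylsilyloxy)-3-[(E)-2-(tributylstannyl)ethenyl]cyclohexa-1,4-dien-1-yl}carbamate | O=C1C=C[C@@](O[Si](CC)(CC)CC)(/C=C/[Sn](CCCC)(CCCC)CCCC)C=C1N(C(=O)OCC[Si](C)(C)C)C(=O)/C=C/C=C/C1CCCCC1 | intermediate
22 | (2E,4E)-5-cyclohexyl-N-{(3S)-3-hydroxy-6-oxo-3-[(E)-2-(tributylstannyl)ethenyl]cyclohexa-1,4-dien-1-yl}penta-2,4-dienamide | O=C1C=C[C@@](O)(/C=C/[Sn](CCCC)(CCCC)CCCC)C=C1NC(=O)/C=C/C=C/C1CCCCC1 | intermediate
23 | (2E,4E)-5-cyclohexyl-N-{(1R,5S,6S)-5-hydroxy-2-oxo-5-[(E)-2-(tributylstannyl)ethenyl]-7-oxabicyclo[4.1.0]hept-3-en-3-yl}penta-2,4-dienamide | O=C(/C=C/C=C/C1CCCCC1)NC1=C[C@](O)(/C=C/[Sn](CCCC)(CCCC)CCCC)[C@H]2O[C@H]2C1=O | intermediate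
24 | glutaconaldehyde potassium salt | [K+].[O-]/C=C/C=C/C=O | starting material
25 | (2E,4E)-5-bromopenta-2,4-dienal | O=C/C=C/C=C/Br | intermediate
26 | (2E,4E)-5-bromopenta-2,4-dienoic acid | OC(=O)/C=C/C=C/Br | intermediate
27 | cyclopentane-1,3-dione | O=C1CCC(=O)C1 | starting material
28 | 2-(hydroxyimino)cyclopentane-1,3-dione | O=C1CCC(=O)C1=NO | intermediate
29 | 2-amino-3-hydroxycyclopent-2-en-1-one hydrochloride | NC1=C(O)CCC1=O.Cl | intermediate
30 | (2E,4E)-5-bromopenta-2,4-dienoyl chloride | ClC(=O)/C=C/C=C/Br | intermediate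
31 | (2E,4E)-5-bromo-N-(2-hydroxy-5-oxocyclopent-1-en-1-yl)penta-2,4-dienamide | O=C(/C=C/C=C/Br)NC1=C(O)CCC1=O | intermediate
32 | (2E,4E)-5-cyclohexyl-N-[(1R,5R,6S)-5-hydroxy-5-{(1E,3E,5E)-7-[(2-hydroxy-5-oxocyclopent-1-en-1-yl)amino]-7-oxohepta-1,3,5-trien-1-yl}-2-oxo-7-oxabicyclo[4.1.0]hept-3-en-3-yl]penta-2,4-dienamide | O=C(/C=C/C=C/C1CCCCC1)NC1=C[C@](O)(/C=C/C=C/C=C/C(=O)NC2=C(O)CCC2=O)[C@H]2O[C@H]2C1=O | target

**Step count**

Total: 18 steps. Longest linear sequence: 9 steps (steps 5–12, then 18, from squaric acid).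

**Steps most likely to fail**

Step 10. The alkyne may insert with the opposite regiochemistry (acyl carbon to the CH terminus). The metallacycle may dissociate to the free vinylketene, which would close onto the C4 vinyl group and aromatise with loss of the stereochemical information. The ynamide may oligomerise on nickel. Fallback (known chemistry, the oxirane made before the carbinol): acid chloride 5, prepared from 4 as in step 3, acylates 2,5-dimethoxyaniline (pyridine, CH2Cl2) to give N-(2,5-dimethoxyphenyl)-(2E,4E)-5-cyclohexylpenta-2,4-dienamide F1. Oxidation with PhI(OAc)2 in MeOH gives the quinone monoketal N-(6,6-dimethoxy-3-oxocyclohexa-1,4-dien-1-yl) dienamide F2. Enantioselective phase-transfer Weitz–Scheffer epoxidation (t-BuOOH, NaOH, N-benzylcinchonidinium chloride or its pseudo-enantiomer, toluene/H2O) gives the (1S,6R)-epoxy ketone F3. Vinyllithium 16 adds to its ketone anti to the oxirane, the usual course for such epoxy ketones, to give the syn-hydroxy epoxide stannane F4. Stille coupling of F4 with 31 (conditions of step 18) gives the trienamide ketal F5, and mild acid hydrolysis of the dimethyl ketal (montmorillonite K10, CH2Cl2) returns to the route at target 32.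

Step 7. Facial discrimination by the remote menthyl group may be poor, and the two epimers may co-elute. Fallback (resolution instead of auxiliary control): squaric acid 10 is esterified with propan-2-ol (toluene, Dean–Stark) to diisopropyl squarate F6. LiAlH(OtBu)3 then HCl gives 3-isopropoxycyclobut-3-ene-1,2-dione F7. Addition of 16 gives racemic 4-hydroxy-3-isopropoxy-4-[(E)-2-(tributylstannyl)ethenyl]cyclobut-2-en-1-one F8. Preparative chromatography on a chiral stationary phase delivers its (4R) enantiomer F9. TESOTf/2,6-lutidine gives the (4R) silyl ether F10, and the i-Bu2AlH/oxalic acid transposition of step 9 returns to the route at 20.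

Step 4. The ambident imide anion may be alkynylated on oxygen or react sluggishly with the iodonium salt, and the Teoc group may be lost during desilylation. Fallback (copper-catalysed C–N coupling instead of hypervalent-iodine alkynyl transfer): 7 is coupled with (bromoethynyl)triisopropylsilane (CuSO4·5H2O 10 mol%, 1,10-phenanthroline 20 mol%, K3PO4, toluene, 80 °C) to give 2-(trimethylsilyl)ethyl N-[(2E,4E)-5-cyclohexylpenta-2,4-dienoyl]-N-[(triisopropylsilyl)ethynyl]carbamate F11. Selective alkynyl desilylation with AgF in MeCN followed by dilute acid returns to the route at 9.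

**Further compounds**

F1 | step 10 | N-(2,5-dimethoxyphenyl)-(2E,4E)-5-cyclohexylpenta-2,4-dienamide | COc1ccc(OC)c(NC(=O)/C=C/C=C/C2CCCCC2)c1
F2 | step 10 | (2E,4E)-5-cyclohexyl-N-(6,6-dimethoxy-3-oxocyclohexa-1,4-dien-1-yl)penta-2,4-dienamide | COC1(OC)C=CC(=O)C=C1NC(=O)/C=C/C=C/C1CCCCC1
F3 | step 10 | (2E,4E)-5-cyclohexyl-N-[(1S,6R)-5,5-dimethoxy-2-oxo-7-oxabicyclo[4.1.0]hept-3-en-4-yl]penta-2,4-dienamide | O=C1C=C(NC(=O)/C=C/C=C/C2CCCCC2)C(OC)(OC)[C@@H]2O[C@H]12
F4 | step 10 | (2E,4E)-5-cyclohexyl-N-{(1S,2S,6R)-2-hydroxy-5,5-dimethoxy-2-[(E)-2-(tributylstannyl)ethenyl]-7-oxabicyclo[4.1.0]hept-3-en-4-yl}penta-2,4-dienamide | COC1(OC)C(NC(=O)/C=C/C=C/C2CCCCC2)=C[C@](O)(/C=C/[Sn](CCCC)(CCCC)CCCC)[C@H]2O[C@@H]12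
F5 | step 10 | (2E,4E)-5-cyclohexyl-N-[(1S,2R,6R)-2-hydroxy-2-{(1E,3E,5E)-7-[(2-hydroxy-5-oxocyclopent-1-en-1-yl)amino]-7-oxohepta-1,3,5-trien-1-yl}-5,5-dimethoxy-7-oxabicyclo[4.1.0]hept-3-en-4-yl]penta-2,4-dienamide | COC1(OC)C(NC(=O)/C=C/C=C/C2CCCCC2)=C[C@](O)(/C=C/C=C/C=C/C(=O)NC2=C(O)CCC2=O)[C@H]2O[C@@H]12
F6 | step 7 | diisopropyl squarate | CC(C)OC1=C(OC(C)C)C(=O)C1=O
F7 | step 7 | 3-isopropoxycyclobut-3-ene-1,2-dione | CC(C)OC1=CC(=O)C1=O
F8 | step 7 | racemic 4-hydroxy-3-isopropoxy-4-[(E)-2-(tributylstannyl)ethenyl]cyclobut-2-en-1-one | CC(C)OC1=CC(=O)C1(O)/C=C/[Sn](CCCC)(CCCC)CCCC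
F9 | step 7 | (4R)-4-hydroxy-3-isopropoxy-4-[(E)-2-(tributylstannyl)ethenyl]cyclobut-2-en-1-one | CC(C)OC1=CC(=O)[C@@]1(O)/C=C/[Sn](CCCC)(CCCC)CCCC
F10 | step 7 | (4R)-3-isopropoxy-4-(triethylsilyloxy)-4-[(E)-2-(tributylstannyl)ethenyl]cyclobut-2-en-1-one | CC(C)OC1=CC(=O)[C@@]1(O[Si](CC)(CC)CC)/C=C/[Sn](CCCC)(CCCC)CCCC
F11 | step 4 | 2-(trimethylsilyl)ethyl N-[(2E,4E)-5-cyclohexylpenta-2,4-dienoyl]-N-[(triisopropylsilyl)ethynyl]carbamate | CC(C)[Si](C(C)C)(C(C)C)C#CN(C(=O)OCC[Si](C)(C)C)C(=O)/C=C/C=C/C1CCCCC1
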